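## Structural features

The target is a germacrane-type ten-membered carbocycle (C1–C10) with two trisubstituted ring alkenes, C1=C10 (Z, methyl C14) and C4=C5 (E, methyl C15). An α-methylene-γ-butyrolactone (C11, C12, C13, ring oxygen on C6) is fused to it at the C6–C7 bond. Four oxygenated stereocentres are contiguous: C6 (S, lactone CH–O), C7 (R, tertiary carbinol and branch point to C11), C8 (S, angelate) and C9 (R, free allylic hydroxyl). In the extended chain O8/O9 are syn, O7/O8 anti and O6/O7 syn, and the lactone is cis-fused (O6 and C11 on the same face). The fragile groups are the exocyclic enoate of the lactone (Michael acceptor), the angelate (Z to E isomerization, migration to O9 or O7), the tertiary allylic alcohol and the medium-ring 1,5-diene (Cope rearrangement, acid-induced transannular cyclization). The real difficulty is to close a strained ten-membered ring with one Z and one E alkene while the fully substituted C7 and its hindered neighbour C8 are already in place. The key step exploits the C1–C2 bond: it joins the sp2 CH end of the Z alkene C1=C10 to an unsubstituted sp3 CH2 and carries no stereocentre, so a Z alkenyl iodide at C1 and a primary borane at C2 can meet there with both alkene geometries set beforehand. A recheck of all descriptors found no error: the open-chain precursor and the macrocycle have the same spatial arrangement as the target (6S,7R,8S,9R), and C7 is formally S in 29–35 only because the silyl group on O6 changes the priority order.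

## Logic of the disconnections

40 ⇒ 39. The Si–O9 bond is re-formed in the retrosynthetic sense. O9 stays masked to the end so that O8 alone is acylated and O6 alone lactonizes. The skeleton is unchanged, but two selectivity problems disappear from all earlier steps. The forward step must remove a hindered secondary silyl ether without touching the Z enoate ester, the methylene lactone or the diene.

39 ⇒ 36. The O6–C12 acyl bond is cut and C12 is taken back to the alcohol level. The Michael-acceptor lactone is then carried through only one further step. The forward oxidation must act on the primary allylic C12 hydroxyl only and the lactol must close on O6; O8 is acylated and O9 silylated, so no other five- or six-membered closure is open.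

36 ⇒ 35 ⇒ 32 + 33 ⇒ 31. The Si–O6 and Si–O12 bonds, then the O8–acyl bond, then the benzylic O8–C bond are cut. Acylation is placed before lactone formation so that the slow esterification of the hindered O8 is done on a robust substrate. The forward steps need acylation at secondary O8 in the presence of tertiary O7–H without Z/E isomerization of 33, and desilylation that distinguishes secondary TES and primary TBS from the secondary TBS on O9.

31 ⇒ 29 (key disconnection). The C1–C2 bond is cut. This is the one ring bond without a stereocentre and with fixed geometry on its sp2 end, so the ring opens to a chain whose four stereocentres and two alkenes can be built by acyclic methods. The forward step needs hydroboration at C2=C3 only and cyclization in preference to oligomerization. The design of 29 is improved in one point: O12 carries TBS and not TES. The 2-metallated allyl ether used for C11 is then stable toward oxygen-to-carbon silyl migration, the primary TES ether on O6 of 19 can be oxidized selectively, and C11=C13 is better shielded from 9-BBN.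

29 ⇒ 28 ⇒ 20 + 25. After removal of the O6 silyl group the C5–C6 bond is cut. This separates the diene (with its E geometry) from the oxygenated chain and lets C6 be set from C7. The forward addition must be chelation-controlled through the O7 alkoxide and must not disturb the alkenyl iodide, so the dienyl nucleophile is used as its magnesium derivative.

20 ⇒ 19 ⇒ 14 + 16. C6 is taken back from aldehyde to silyl ether and the C7–C11 bond is cut. The tertiary carbinol becomes a ketone whose only α-stereocentre (C8) carries the chelating PMB ether. The forward addition must follow the Cram-chelate mode through O8, so O6 and O9 are silyl ethers (poor ligands) and the nucleophile is an alkenylmagnesium species.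

14 ⇒ 13 ⇒ 12 ⇒ 11. The C7 carbonyl, the O6 silyl group and the two C–O bonds at C6 and C7 are removed; a vinyl group remains. The α-silyloxy ketone is thus reached without any regioselective enolization of an unsymmetrical ketone, and O6 and O8 are differentiated from the outset. The forward dihydroxylation must choose the vinyl group over the iodoalkene; its C7 selectivity is irrelevant.

11 ⇒ 10 ⇒ 8. The Si–O9 bond, then the C10–C14 and C1–I bonds are cut, leaving a terminal alkyne. The free O9 hydroxyl is needed as the directing group for anti addition, so this step is placed before O9 is protected and before any carbonyl group exists. The forward step must deliver methyl to C10 and iodine to C1 with Z geometry.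

8 ⇒ 3 + 4. The C8–C9 bond is cut. Both stereocentres arise in one reagent-controlled step, O8 already carries PMB and O9 is left free. The forward reaction needs a Z γ-alkoxyallyl boron reagent (syn) with chiral ligands (absolute control).

25 ⇒ 24 ⇒ 23 ⇒ 21, 16 ⇒ 15 and 3 ⇒ 1 + 2. These are one C=C bond (C2=C3), the C4–C15 and C5–I bonds, one Si–O bond and one C–O bond; each leads to a commodity chemical. The only demand is syn carbometalation of 21 to fix the E geometry.

## Other disconnections considered

Alternative 1: The C7–C11 bond is cut in a precursor that already holds the ten-membered ring, ketone A1 (C7 ketone, O6 acrylate, O8 angelate, O9 TES). In the forward step a nucleophilic catalyst (quinuclidine or PMe3) would add to the acrylate, the zwitterionic enolate would attack C7 (5-exo closure), and loss of the catalyst would give A2, the 9-O-TES ether of the target.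
- In favour: one step forms the C7–C11 bond, the tertiary carbinol, the lactone and the exocyclic methylene, with no oxidation-state or protecting-group change at C11–C13.
- In favour: the O6 tether forces delivery to the O6 face of the ketone, which is the cis ring fusion of the target. C7 would therefore be controlled more directly than by the chelation-controlled addition of the chosen plan.
- In favour: A2 is one deprotection from the target, against five steps after ring closure in the chosen plan. On late-stage step economy this alternative is clearly better.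
- Against: ketones are poor Morita–Baylis–Hillman acceptors. In A1 the ketone is flanked by two α-acyloxy stereocentres (C6, C8) that can epimerize or eliminate under amine or phosphine catalysis. The same catalysts add reversibly to the angelate and would isomerize it.
- Against: A1 must itself come from a ring closure that is no easier than the one chosen, so the macrocyclization problem is moved, not removed.
- Comparison: Alternative 1 is superior in concept and in late-stage economy but rests on a mechanistically fragile step at the very end. The chosen plan puts its risk in a stereochemically neutral C–C coupling.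

Alternative 2: The C6–C7 bond is cut, leading back to the thirteen-membered diallylic ether A3 (oxygen between C6 and C13, C7=C11 enol ether; drawn here with C8 and C13 cis on that alkene). In the forward step s-BuLi would remove an α-oxy allylic proton at C6 and the carbanion would shift [2,3] onto C7, giving the ten-membered carbocycle A4 with free O6–H and the C11=C13 methylene.
- In favour: a thirteen-membered ether is easier to close than a ten-membered carbocycle, so the strain is paid in a sigmatropic step and no high dilution is needed at the ring-forming C–C bond. Here it is better than the chosen plan.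
- In favour: the step would set C6 and C7 and unveil the methylene in one event, whereas the chosen key step creates no stereocentre.
- Against: C13–H is also α-oxy and allylic, so deprotonation there, [1,2] shifts and elimination of the allylic C8 oxygen compete.
- Against: the migration terminus C7 is a fully substituted, electron-rich enol ether carbon, and the C6/C7 configurations would depend on the folding of a flexible macrocyclic transition state and on an enol ether geometry that is itself hard to secure.
- Against: A4 carries two MOM ethers (O7, O8) that must be told apart and removed late under acid.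
- Comparison: the total step count is roughly equal, and the alternative is better in ring-strain management, but its stereochemical predictability is lower than that of two acyclic chelation-controlled additions.

Alternative 3: The C1=C10 and C4=C5 alkenes are reconnected as the cyclobutane bonds C1–C4 and C5–C10 of the cis,anti,cis tricyclic ketone A5 (accessible in principle by enone–cyclobutene photocycloaddition). Flash thermolysis would cleave the central cyclobutane and give the Z,E-cyclodecadienone A6.
- In favour: no macrocyclization is needed at all. Strain release drives the ring opening and the cis,anti,cis geometry translates into one Z and one E alkene. For construction of the carbocycle itself this is shorter and entropically better than the chosen plan.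
- Against: which of the two alkenes becomes Z is set by conformational effects and not by design.
- Against: the high temperature endangers the β-oxygenated ketone (elimination) and invites Cope rearrangement of the 1,5-diene produced.
- Against: A6 is far from the target. C11–C13 are missing, C7 is a secondary PMB ether that must become a ketone and accept the C11 unit with facial control on a flexible ring, and the C9 ketone must be reduced to the 9R alcohol.
- Comparison: elegant and equal or better for the ring, but clearly worse in total step count and in control at C7 and C9 than the chosen plan, where all four stereocentres are settled before the ring exists.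

Key step: step 16

Assumption: the γ-alkoxyallylborane 6 is taken to follow the facial sense of the parent B-allyl reagent of the same pinene series (si-face attack on the aldehyde); should the correlation demand it, the borinate from (−)-α-pinene would be used with no other change.

## Steps

Step 1
Reactants: 1 4-methoxybenzyl alcohol; 2 allyl bromide
Product: 3 allyl 4-methoxybenzyl ether
Conditions: NaH, Bu4NI (cat.), THF, 0 °C to rt
Reagents that add atoms: none
Why: Williamson ether synthesis; the sodium alkoxide of 1 displaces bromide from 2 by SN2 and no stereocentre is involved.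

Step 2
Reactants: 3 allyl 4-methoxybenzyl ether; 4 3-(trimethylsilyl)propynal
Product: 8 (3R,4R)-4-(4-methoxybenzyloxy)hex-5-en-1-yn-3-ol, via allyllithium 5 (not isolated), via allylborane 6 (not isolated), via C-silylated enynol 7 (not isolated)
Conditions: s-BuLi, THF, −78 °C; (−)-Ipc2BOMe, −78 °C; BF3·OEt2; then 4, −78 °C; NaOH, H2O2, 0 °C to rt; K2CO3, MeOH, rt
Reagents that add atoms: none
Why: Brown γ-alkoxyallylboration: the oxygen-chelated Z allyllithium 5 is trapped on boron at the carbon remote from oxygen, and the Z borane 6 reacts with 4 through a chair six-membered transition state, so O8 and O9 should emerge syn. The isopinocampheyl groups from (+)-α-pinene should direct the allyl group to the si face of the aldehyde (C9 R, hence C8 R in this compound). Peroxide work-up frees the alcohol and methanolic K2CO3 removes the alkynyl silyl group of 7.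

Step 3
Reactants: 8 (3R,4R)-4-(4-methoxybenzyloxy)hex-5-en-1-yn-3-ol
Product: 10 (1Z,3R,4R)-1-iodo-4-(4-methoxybenzyloxy)-2-methylhexa-1,5-dien-3-ol, via oxamagnesacycle 9 (not isolated)
Conditions: MeMgBr (4 equiv), CuI (0.3 equiv), THF, −20 °C to rt; then I2, −78 to 0 °C
Reagents that add atoms: methylmagnesium bromide C[Mg]Br; iodine II
Why: Copper-catalysed anti-carbomagnesiation of a propargylic alkoxide: methyl is delivered to C10 and magnesium to C1 on the opposite side, held by the O9 alkoxide in the five-membered chelate 9. Iodinolysis of the C1–Mg bond with retention should give the Z iodide; the vinyl group and the unactivated allylic ether are not expected to react.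

Step 4
Reactants: 10 (1Z,3R,4R)-1-iodo-4-(4-methoxybenzyloxy)-2-methylhexa-1,5-dien-3-ol
Product: 11 tert-butyl{[(1Z,3R,4R)-1-iodo-4-(4-methoxybenzyloxy)-2-methylhexa-1,5-dien-3-yl]oxy}dimethylsilane
Conditions: TBSOTf, 2,6-lutidine, CH2Cl2, −78 to 0 °C
Reagents that add atoms: tert-butyldimethylsilyl triflate CC(C)(C)[Si](C)(C)OS(=O)(=O)C(F)(F)F
Why: Silylation of a hindered secondary allylic alcohol with a silyl triflate and a hindered base; no stereocentre is touched, and O9 becomes a non-chelating group for step 9.

Step 5
Reactants: 11 tert-butyl{[(1Z,3R,4R)-1-iodo-4-(4-methoxybenzyloxy)-2-methylhexa-1,5-dien-3-yl]oxy}dimethylsilane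
Product: 12 (3R,4R,5Z)-4-(tert-butyldimethylsilyloxy)-6-iodo-3-(4-methoxybenzyloxy)-5-methylhex-5-ene-1,2-diol (both C2 epimers)
Conditions: OsO4 (3 mol%), NMO, acetone/H2O, rt
Reagents that add atoms: N-methylmorpholine N-oxide C[N+]1([O-])CCOCC1; water O
Why: Upjohn dihydroxylation: OsO4 adds to the unhindered monosubstituted alkene, while the iodine-bearing trisubstituted alkene is electron-poor and shielded. The configuration of the new carbinol (C7 of the target) is irrelevant because it is oxidized in step 7.

Step 6
Reactants: 12 (3R,4R,5Z)-4-(tert-butyldimethylsilyloxy)-6-iodo-3-(4-methoxybenzyloxy)-5-methylhex-5-ene-1,2-diol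
Product: 13 (3R,4R,5Z)-4-(tert-butyldimethylsilyloxy)-6-iodo-3-(4-methoxybenzyloxy)-5-methyl-1-(triethylsilyloxy)hex-5-en-2-ol (both C2 epimers)
Conditions: TESCl (1.05 equiv), imidazole, CH2Cl2, −78 to −40 °C
Reagents that add atoms: chlorotriethylsilane CC[Si](CC)(CC)Cl
Why: Sterically controlled silylation of the primary hydroxyl of a 1,2-diol at low temperature; the secondary hydroxyl next to the branched C8 should stay free.

Step 7
Reactants: 13 (3R,4R,5Z)-4-(tert-butyldimethylsilyloxy)-6-iodo-3-(4-methoxybenzyloxy)-5-methyl-1-(triethylsilyloxy)hex-5-en-2-ol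
Product: 14 (3S,4R,5Z)-4-(tert-butyldimethylsilyloxy)-6-iodo-3-(4-methoxybenzyloxy)-5-methyl-1-(triethylsilyloxy)hex-5-en-2-one
Conditions: Dess–Martin periodinane, NaHCO3, CH2Cl2, 0 °C to rt
Reagents that add atoms: none
Why: Dess–Martin oxidation under buffered, non-basic conditions, so the α-stereocentre C8 should not epimerize and the β-silyloxy group should not be eliminated. Both epimers of 13 converge on one ketone (C8 becomes S only through the change in priorities).

Step 8
Reactants: 15 2-bromoprop-2-en-1-ol
Product: 16 (2-bromoallyloxy)(tert-butyl)dimethylsilane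
Conditions: TBSCl, imidazole, CH2Cl2, 0 °C to rt
Reagents that add atoms: tert-butyldimethylsilyl chloride CC(C)(C)[Si](C)(C)Cl
Why: Standard silylation of a primary allylic alcohol; TBS is chosen because it resists oxygen-to-carbon migration in the metallated reagent of step 9.

Step 9
Reactants: 14 (3S,4R,5Z)-4-(tert-butyldimethylsilyloxy)-6-iodo-3-(4-methoxybenzyloxy)-5-methyl-1-(triethylsilyloxy)hex-5-en-2-one; 16 (2-bromoallyloxy)(tert-butyl)dimethylsilane
Product: 19 (2R,3S,4R,5Z)-4-(tert-butyldimethylsilyloxy)-2-[3-(tert-butyldimethylsilyloxy)prop-1-en-2-yl]-6-iodo-3-(4-methoxybenzyloxy)-5-methyl-1-(triethylsilyloxy)hex-5-en-2-ol, via alkenyllithium 17 (not isolated), via alkenylmagnesium bromide 18 (not isolated)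
Conditions: 16 (2.5 equiv), t-BuLi (5 equiv), Et2O, −78 °C; MgBr2·OEt2, −78 °C; then 14, Et2O/CH2Cl2, −78 °C
Reagents that add atoms: none
Why: Bromine–lithium exchange and transmetalation to magnesium at −78 °C, then Cram-chelate addition: magnesium bridges the C7 carbonyl oxygen and the basic PMB ether oxygen on C8 (the silyl ethers on O6 and O9 are poor ligands), and the alkenyl group enters the five-membered chelate on the face away from the C9 branch. This should give the tertiary carbinol with O7 anti to O8 (C7 R here). The magnesium reagent does not exchange with the alkenyl iodide and is less basic than 17, which limits enolization.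

Step 10
Reactants: 19 (2R,3S,4R,5Z)-4-(tert-butyldimethylsilyloxy)-2-[3-(tert-butyldimethylsilyloxy)prop-1-en-2-yl]-6-iodo-3-(4-methoxybenzyloxy)-5-methyl-1-(triethylsilyloxy)hex-5-en-2-ol
Product: 20 (2S,3S,4R,5Z)-4-(tert-butyldimethylsilyloxy)-2-[3-(tert-butyldimethylsilyloxy)prop-1-en-2-yl]-2-hydroxy-6-iodo-3-(4-methoxybenzyloxy)-5-methylhex-5-enal
Conditions: (COCl)2, DMSO, CH2Cl2, −78 to −40 °C; Et3N, −78 °C to rt
Reagents that add atoms: none
Why: Swern oxidation applied directly to a primary triethylsilyl ether: the chlorosulfonium reagent cleaves the unhindered primary O–Si bond and the alkoxysulfonium ion collapses to the aldehyde on addition of base. Primary and secondary TBS ethers and the tertiary alcohol are inert under these conditions. C7 is quaternary and cannot epimerize (its label changes to S through priorities only).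

Step 11
Reactants: 21 prop-2-yn-1-ol
Product: 23 (E)-3-iodo-2-methylprop-2-en-1-ol, via alkenylalane 22 (not isolated)
Conditions: Me3Al, Cp2ZrCl2 (0.25 equiv), CH2Cl2, 0 °C to rt; then I2, THF, −30 to 0 °C
Reagents that add atoms: trimethylaluminium C[Al](C)C; iodine II
Why: Negishi zirconium-catalysed carboalumination: methyl and aluminium add syn across the alkyne with methyl on the internal carbon; iodinolysis with retention should give the E iodide.

Step 12
Reactants: 23 (E)-3-iodo-2-methylprop-2-en-1-ol
Product: 24 (E)-3-iodo-2-methylprop-2-enal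
Conditions: MnO2, CH2Cl2, rt
Reagents that add atoms: none
Why: Allylic oxidation with activated MnO2 under neutral conditions, which should leave the alkene geometry unchanged; the enal is used without storage.

Step 13
Reactants: 24 (E)-3-iodo-2-methylprop-2-enal
Product: 25 (E)-1-iodo-2-methylbuta-1,3-diene
Conditions: Ph3PCH3Br, NaN(SiMe3)2, THF, 0 °C; then 24, −78 to 0 °C
Reagents that add atoms: methyltriphenylphosphonium bromide C[P+](c1ccccc1)(c1ccccc1)c1ccccc1.[Br-]
Why: Wittig methylenation of a non-enolizable enal; the E iodoalkene is not involved, and the volatile diene is kept as a titrated solution in Et2O.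

Step 14
Reactants: 20 (2S,3S,4R,5Z)-4-(tert-butyldimethylsilyloxy)-2-[3-(tert-butyldimethylsilyloxy)prop-1-en-2-yl]-2-hydroxy-6-iodo-3-(4-methoxybenzyloxy)-5-methylhex-5-enal; 25 (E)-1-iodo-2-methylbuta-1,3-diene
Product: 28 (3E,5S,6R,7S,8R,9Z)-8-(tert-butyldimethylsilyloxy)-6-[3-(tert-butyldimethylsilyloxy)prop-1-en-2-yl]-10-iodo-7-(4-methoxybenzyloxy)-3,9-dimethyldeca-1,3,9-triene-5,6-diol, via dienyllithium 26 (not isolated), via dienylmagnesium bromide 27 (not isolated)
Conditions: 25 (3 equiv), t-BuLi (6 equiv), Et2O, −78 °C; MgBr2·OEt2; then 20, CH2Cl2, −78 to −40 °C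
Reagents that add atoms: none
Why: Iodine–lithium exchange with retention and transmetalation give the E dienyl Grignard reagent; its first equivalent deprotonates O7–H and the magnesium alkoxide chelates the aldehyde oxygen (Cram cyclic model, with O8 as a possible third ligand). The second equivalent should then attack C6 from the face opposite the branched C8 substituent, giving the 6S carbinol with O6 syn to O7. The magnesium species does not exchange with the Z alkenyl iodide.

Step 15
Reactants: 28 (3E,5S,6R,7S,8R,9Z)-8-(tert-butyldimethylsilyloxy)-6-[3-(tert-butyldimethylsilyloxy)prop-1-en-2-yl]-10-iodo-7-(4-methoxybenzyloxy)-3,9-dimethyldeca-1,3,9-triene-5,6-diol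
Product: 29 (3E,5S,6S,7S,8R,9Z)-8-(tert-butyldimethylsilyloxy)-6-[3-(tert-butyldimethylsilyloxy)prop-1-en-2-yl]-10-iodo-7-(4-methoxybenzyloxy)-3,9-dimethyl-5-(triethylsilyloxy)deca-1,3,9-trien-6-ol
Conditions: TESCl, imidazole, DMAP (cat.), CH2Cl2, 0 °C
Reagents that add atoms: chlorotriethylsilane CC[Si](CC)(CC)Cl
Why: Silylation of the secondary allylic hydroxyl in preference to the tertiary one on steric grounds; this keeps a free secondary alcohol away from 9-BBN in the key step.

Step 16
Reactants: 29 (3E,5S,6S,7S,8R,9Z)-8-(tert-butyldimethylsilyloxy)-6-[3-(tert-butyldimethylsilyloxy)prop-1-en-2-yl]-10-iodo-7-(4-methoxybenzyloxy)-3,9-dimethyl-5-(triethylsilyloxy)deca-1,3,9-trien-6-ol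
Product: 31 (1(10)Z,4E,6S,7S,8S,9R)-9,12-bis(tert-butyldimethylsilyloxy)-8-(4-methoxybenzyloxy)-6-(triethylsilyloxy)germacra-1(10),4,11(13)-trien-7-ol, via B-alkyl-9-BBN borane 30 (not isolated)
Conditions: 9-BBN (1.6 equiv), THF, 0 °C to rt; then added over 10 h to PdCl2(dppf)·CH2Cl2 (20 mol%), AsPh3 (40 mol%), Cs2CO3, DMF/THF/H2O, 50 °C, final 1 mM
Reagents that add atoms: none
Why: 9-BBN adds syn across the only monosubstituted alkene through a four-centre transition state and places boron on the terminal C2, so that the homoallylic borane 30 forms without touching the conjugated C4=C5 bond. Zerovalent palladium generated from PdCl2(dppf) inserts into the C1–I bond with retention of the Z geometry; the base-activated borate of 30 then transfers its primary alkyl group to palladium, and reductive elimination from the eleven-membered palladacycle forms C1–C2. The closest known reaction type is the B-alkyl Suzuki–Miyaura coupling of 9-BBN boranes made in situ with alkenyl iodides, including its macrocyclic variants, which is precedented but demanding for a ten-membered ring. The carbocycle is closed end to end by this C(sp3)–C(sp2) reductive elimination; the wide bite angle of dppf and the AsPh3 additive favour transmetalation and reductive elimination over β-hydride elimination of the alkylpalladium species. No stereocentre is created: C6–C9 and both alkene geometries enter fixed, and the palladium steps are stereoretentive. The step needs site-selective hydroboration, which the substrate secures because C4=C5 and the iodoalkene are trisubstituted, while C11=C13 is flanked by the quaternary C7, deactivated by two allylic oxygens and screened by the TBS group. It also needs ring closure to outrun oligomerization, which slow addition of 30 to the catalyst at about 1 mM should provide, helped by the Z alkene at C1 and the E alkene at C4 that already bend the chain.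

Step 17
Reactants: 31 (1(10)Z,4E,6S,7S,8S,9R)-9,12-bis(tert-butyldimethylsilyloxy)-8-(4-methoxybenzyloxy)-6-(triethylsilyloxy)germacra-1(10),4,11(13)-trien-7-ol
Product: 32 (1(10)Z,4E,6S,7S,8S,9R)-9,12-bis(tert-butyldimethylsilyloxy)-6-(triethylsilyloxy)germacra-1(10),4,11(13)-triene-7,8-diol
Conditions: DDQ, CH2Cl2/pH 7 phosphate buffer, 0 °C
Reagents that add atoms: none
Why: Oxidative cleavage of the PMB ether: DDQ converts the electron-rich benzyl ether into an oxocarbenium ion that water hydrolyses to the free O8 hydroxyl. The aqueous buffer should prevent acetal formation with the neighbouring O7–H and protect the TES ether from the acidic hydroquinone.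

Step 18
Reactants: 32 (1(10)Z,4E,6S,7S,8S,9R)-9,12-bis(tert-butyldimethylsilyloxy)-6-(triethylsilyloxy)germacra-1(10),4,11(13)-triene-7,8-diol; 33 angelic acid
Product: 35 (1(10)Z,4E,6S,7S,8S,9R)-9,12-bis(tert-butyldimethylsilyloxy)-7-hydroxy-6-(triethylsilyloxy)germacra-1(10),4,11(13)-trien-8-yl (Z)-2-methylbut-2-enoate, via mixed anhydride 34 (not isolated)
Conditions: 33, 2,4,6-trichlorobenzoyl chloride, Et3N, toluene, rt; then 32, 75 °C
Reagents that add atoms: none
Why: Yamaguchi-type esterification through the mixed anhydride 34, which is attacked at the less hindered angeloyl carbonyl. No nucleophilic catalyst is present that could add to the Z enoate and isomerize it to the tiglate, and the secondary O8–H should react in preference to the tertiary O7–H.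

Step 19
Reactants: 35 (1(10)Z,4E,6S,7S,8S,9R)-9,12-bis(tert-butyldimethylsilyloxy)-7-hydroxy-6-(triethylsilyloxy)germacra-1(10),4,11(13)-trien-8-yl (Z)-2-methylbut-2-enoate
Product: 36 (1(10)Z,4E,6S,7R,8S,9R)-9-(tert-butyldimethylsilyloxy)-6,7,12-trihydroxygermacra-1(10),4,11(13)-trien-8-yl (Z)-2-methylbut-2-enoate
Conditions: HF·pyridine, pyridine, THF, 0 °C to rt
Reagents that add atoms: none
Why: Fluoride-mediated desilylation graded by steric access: the secondary TES ether and the primary allylic TBS ether should cleave well before the secondary TBS ether on O9, which is flanked by the C8 ester and the C10 branch. The buffered acidic medium does not promote acyl migration.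

Step 20
Reactants: 36 (1(10)Z,4E,6S,7R,8S,9R)-9-(tert-butyldimethylsilyloxy)-6,7,12-trihydroxygermacra-1(10),4,11(13)-trien-8-yl (Z)-2-methylbut-2-enoate
Product: 39 (1(10)Z,4E,6S,7R,8S,9R)-8-angeloyloxy-9-(tert-butyldimethylsilyloxy)-7-hydroxygermacra-1(10),4,11(13)-trien-12,6-olide, via enal 37 (not isolated), via lactol 38 (not isolated)
Conditions: TEMPO (20 mol%), PhI(OAc)2 (3 equiv), CH2Cl2, rt
Reagents that add atoms: none
Why: TEMPO/PhI(OAc)2 oxidative lactonization: the oxoammonium species oxidizes only the primary allylic alcohol to the enal 37, O6–H adds to the formyl group to give the five-membered lactol 38, and a second oxidation gives the α-methylene lactone. O8 is acylated and O9 silylated, so O6 is the only hydroxyl that can close a five-membered ring, and the tertiary O7–H cannot be oxidized.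

Step 21
Reactants: 39 (1(10)Z,4E,6S,7R,8S,9R)-8-angeloyloxy-9-(tert-butyldimethylsilyloxy)-7-hydroxygermacra-1(10),4,11(13)-trien-12,6-olide
Product: 40 (1(10)Z,4E,6S,7R,8S,9R)-8-angeloyloxy-7,9-dihydroxygermacra-1(10),4,11(13)-trien-12,6-olide (CNP0292337.1)
Conditions: HF·pyridine, THF, 0 °C to rt (polypropylene vessel)
Reagents that add atoms: none
Why: Acidic fluoride desilylation of the last silyl ether; the medium is neither basic nor nucleophilic enough for acyl migration from O8 to O9 or conjugate addition to the methylene lactone, and it is too weakly acidic for transannular cyclization of the diene.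

## Compound list

1 | 4-methoxybenzyl alcohol | COc1ccc(CO)cc1 | starting material
2 | allyl bromide | C=CCBr | starting material
3 | allyl 4-methoxybenzyl ether | C=CCOCc1ccc(OC)cc1 | intermediate
4 | 3-(trimethylsilyl)propynal | C[Si](C)(C)C#CC=O | starting material
5 | (Z)-3-(4-methoxybenzyloxy)allyllithium (not isolated) | [Li]C/C=C\OCc1ccc(OC)cc1 | intermediate
6 | [(Z)-3-(4-methoxybenzyloxy)allyl]diisopinocampheylborane, Ipc groups from (+)-α-pinene (not isolated) | COc1ccc(CO/C=C\CB([C@@H]2C[C@@H]3C[C@H]([C@H]2C)C3(C)C)[C@@H]2C[C@@H]3C[C@H]([C@H]2C)C3(C)C)cc1 | intermediate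
7 | (3R,4R)-4-(4-methoxybenzyloxy)-1-(trimethylsilyl)hex-5-en-1-yn-3-ol (not isolated) | C=C[C@@H](OCc1ccc(OC)cc1)[C@H](O)C#C[Si](C)(C)C | intermediate
8 | (3R,4R)-4-(4-methoxybenzyloxy)hex-5-en-1-yn-3-ol | C=C[C@@H](OCc1ccc(OC)cc1)[C@H](O)C#C | intermediate
9 | five-membered alkenylmagnesium alkoxide chelate from anti addition of Me–Mg to 8 (not isolated) | C=C[C@@H](OCc1ccc(OC)cc1)[C@@H]1O[Mg]C=C1C | intermediate
10 | (1Z,3R,4R)-1-iodo-4-(4-methoxybenzyloxy)-2-methylhexa-1,5-dien-3-ol | C=C[C@@H](OCc1ccc(OC)cc1)[C@H](O)/C(C)=C\I | intermediate
11 | tert-butyl{[(1Z,3R,4R)-1-iodo-4-(4-methoxybenzyloxy)-2-methylhexa-1,5-dien-3-yl]oxy}dimethylsilane | C=C[C@@H](OCc1ccc(OC)cc1)[C@H](O[Si](C)(C)C(C)(C)C)/C(C)=C\I | intermediate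
12 | (3R,4R,5Z)-4-(tert-butyldimethylsilyloxy)-6-iodo-3-(4-methoxybenzyloxy)-5-methylhex-5-ene-1,2-diol, both C2 epimers | OCC(O)[C@@H](OCc1ccc(OC)cc1)[C@H](O[Si](C)(C)C(C)(C)C)/C(C)=C\I | intermediate
13 | (3R,4R,5Z)-4-(tert-butyldimethylsilyloxy)-6-iodo-3-(4-methoxybenzyloxy)-5-methyl-1-(triethylsilyloxy)hex-5-en-2-ol, both C2 epimers | CC[Si](CC)(CC)OCC(O)[C@@H](OCc1ccc(OC)cc1)[C@H](O[Si](C)(C)C(C)(C)C)/C(C)=C\I | intermediate
14 | (3S,4R,5Z)-4-(tert-butyldimethylsilyloxy)-6-iodo-3-(4-methoxybenzyloxy)-5-methyl-1-(triethylsilyloxy)hex-5-en-2-one | CC[Si](CC)(CC)OCC(=O)[C@@H](OCc1ccc(OC)cc1)[C@H](O[Si](C)(C)C(C)(C)C)/C(C)=C\I | intermediate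
15 | 2-bromoprop-2-en-1-ol | C=C(Br)CO | starting material
16 | (2-bromoallyloxy)(tert-butyl)dimethylsilane | C=C(Br)CO[Si](C)(C)C(C)(C)C | intermediate
17 | {3-[(tert-butyldimethylsilyl)oxy]prop-1-en-2-yl}lithium (not isolated) | [Li]C(=C)CO[Si](C)(C)C(C)(C)C | intermediate
18 | {3-[(tert-butyldimethylsilyl)oxy]prop-1-en-2-yl}magnesium bromide (not isolated) | Br[Mg]C(=C)CO[Si](C)(C)C(C)(C)C | intermediate
19 | (2R,3S,4R,5Z)-4-(tert-butyldimethylsilyloxy)-2-[3-(tert-butyldimethylsilyloxy)prop-1-en-2-yl]-6-iodo-3-(4-methoxybenzyloxy)-5-methyl-1-(triethylsilyloxy)hex-5-en-2-ol | CC[Si](CC)(CC)OC[C@](O)(C(=C)CO[Si](C)(C)C(C)(C)C)[C@@H](OCc1ccc(OC)cc1)[C@H](O[Si](C)(C)C(C)(C)C)/C(C)=C\I | intermediate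
20 | (2S,3S,4R,5Z)-4-(tert-butyldimethylsilyloxy)-2-[3-(tert-butyldimethylsilyloxy)prop-1-en-2-yl]-2-hydroxy-6-iodo-3-(4-methoxybenzyloxy)-5-methylhex-5-enal | O=C[C@](O)(C(=C)CO[Si](C)(C)C(C)(C)C)[C@@H](OCc1ccc(OC)cc1)[C@H](O[Si](C)(C)C(C)(C)C)/C(C)=C\I | intermediate
21 | prop-2-yn-1-ol | C#CCO | starting material
22 | (E)-alkenylalane from methylalumination of 21, O- and C-bound AlMe2 (not isolated) | C[Al](C)OC/C(C)=C/[Al](C)C | intermediate
23 | (E)-3-iodo-2-methylprop-2-en-1-ol | OC/C(C)=C/I | intermediate
24 | (E)-3-iodo-2-methylprop-2-enal | O=C/C(C)=C/I | intermediate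
25 | (E)-1-iodo-2-methylbuta-1,3-diene | C=C/C(C)=C/I | intermediate
26 | [(1E)-2-methylbuta-1,3-dien-1-yl]lithium (not isolated) | C=C/C(C)=C/[Li] | intermediate
27 | [(1E)-2-methylbuta-1,3-dien-1-yl]magnesium bromide (not isolated) | C=C/C(C)=C/[Mg]Br | intermediate
28 | (3E,5S,6R,7S,8R,9Z)-8-(tert-butyldimethylsilyloxy)-6-[3-(tert-butyldimethylsilyloxy)prop-1-en-2-yl]-10-iodo-7-(4-methoxybenzyloxy)-3,9-dimethyldeca-1,3,9-triene-5,6-diol | C=C/C(C)=C/[C@H](O)[C@](O)(C(=C)CO[Si](C)(C)C(C)(C)C)[C@@H](OCc1ccc(OC)cc1)[C@H](O[Si](C)(C)C(C)(C)C)/C(C)=C\I | intermediate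
29 | (3E,5S,6S,7S,8R,9Z)-8-(tert-butyldimethylsilyloxy)-6-[3-(tert-butyldimethylsilyloxy)prop-1-en-2-yl]-10-iodo-7-(4-methoxybenzyloxy)-3,9-dimethyl-5-(triethylsilyloxy)deca-1,3,9-trien-6-ol (open-chain precursor of the key step) | C=C/C(C)=C/[C@H](O[Si](CC)(CC)CC)[C@](O)(C(=C)CO[Si](C)(C)C(C)(C)C)[C@@H](OCc1ccc(OC)cc1)[C@H](O[Si](C)(C)C(C)(C)C)/C(C)=C\I | intermediate
30 | B-alkyl-9-BBN borane of 29, boron on C2 (not isolated) | C(CB1C2CCCC1CCC2)/C(C)=C/[C@H](O[Si](CC)(CC)CC)[C@](O)(C(=C)CO[Si](C)(C)C(C)(C)C)[C@@H](OCc1ccc(OC)cc1)[C@H](O[Si](C)(C)C(C)(C)C)/C(C)=C\I | intermediate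
31 | (1(10)Z,4E,6S,7S,8S,9R)-9,12-bis(tert-butyldimethylsilyloxy)-8-(4-methoxybenzyloxy)-6-(triethylsilyloxy)germacra-1(10),4,11(13)-trien-7-ol (product of the key step) | CC[Si](CC)(CC)O[C@H]1/C=C(\C)CC/C=C(/C)[C@@H](O[Si](C)(C)C(C)(C)C)[C@H](OCc2ccc(OC)cc2)[C@@]1(O)C(=C)CO[Si](C)(C)C(C)(C)C | intermediate
32 | (1(10)Z,4E,6S,7S,8S,9R)-9,12-bis(tert-butyldimethylsilyloxy)-6-(triethylsilyloxy)germacra-1(10),4,11(13)-triene-7,8-diol | CC[Si](CC)(CC)O[C@H]1/C=C(\C)CC/C=C(/C)[C@@H](O[Si](C)(C)C(C)(C)C)[C@H](O)[C@@]1(O)C(=C)CO[Si](C)(C)C(C)(C)C | intermediate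
33 | angelic acid, (Z)-2-methylbut-2-enoic acid | C/C=C(/C)C(=O)O | starting material
34 | angelic 2,4,6-trichlorobenzoic anhydride (not isolated) | C/C=C(/C)C(=O)OC(=O)c1c(Cl)cc(Cl)cc1Cl | intermediate
35 | (1(10)Z,4E,6S,7S,8S,9R)-9,12-bis(tert-butyldimethylsilyloxy)-7-hydroxy-6-(triethylsilyloxy)germacra-1(10),4,11(13)-trien-8-yl (Z)-2-methylbut-2-enoate | CC[Si](CC)(CC)O[C@H]1/C=C(\C)CC/C=C(/C)[C@@H](O[Si](C)(C)C(C)(C)C)[C@H](OC(=O)/C(C)=C\C)[C@@]1(O)C(=C)CO[Si](C)(C)C(C)(C)C | intermediate
36 | (1(10)Z,4E,6S,7R,8S,9R)-9-(tert-butyldimethylsilyloxy)-6,7,12-trihydroxygermacra-1(10),4,11(13)-trien-8-yl (Z)-2-methylbut-2-enoate | O[C@H]1/C=C(\C)CC/C=C(/C)[C@@H](O[Si](C)(C)C(C)(C)C)[C@H](OC(=O)/C(C)=C\C)[C@@]1(O)C(=C)CO | intermediate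
37 | C12 enal of 36 (not isolated) | O[C@H]1/C=C(\C)CC/C=C(/C)[C@@H](O[Si](C)(C)C(C)(C)C)[C@H](OC(=O)/C(C)=C\C)[C@@]1(O)C(=C)C=O | intermediate
38 | 12,6-lactol, both C12 epimers (not isolated) | C=C1C(O)O[C@H]2/C=C(\C)CC/C=C(/C)[C@@H](O[Si](C)(C)C(C)(C)C)[C@H](OC(=O)/C(C)=C\C)[C@@]12O | intermediate
39 | (1(10)Z,4E,6S,7R,8S,9R)-8-angeloyloxy-9-(tert-butyldimethylsilyloxy)-7-hydroxygermacra-1(10),4,11(13)-trien-12,6-olide | C=C1C(=O)O[C@H]2/C=C(\C)CC/C=C(/C)[C@@H](O[Si](C)(C)C(C)(C)C)[C@H](OC(=O)/C(C)=C\C)[C@@]12O | intermediate
40 | (1(10)Z,4E,6S,7R,8S,9R)-8-angeloyloxy-7,9-dihydroxygermacra-1(10),4,11(13)-trien-12,6-olide (CNP0292337.1) | C=C1C(=O)O[C@H]2/C=C(\C)CC/C=C(/C)[C@@H](O)[C@H](OC(=O)/C(C)=C\C)[C@@]12O | target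

## Step count and least certain steps

Total step count: 21. Longest linear sequence: 17 steps (steps 1–7, 9, 10 and 14–21); the two side branches are steps 8 and 11–13.

Step 16 (key step). The most likely failure is intermolecular coupling or protodeboronation and β-hydride elimination outrunning ring closure, because the ten-membered transition state carries transannular strain and the alkylpalladium intermediate is long-lived at high dilution; partial hydroboration of C11=C13 is the second concern. The fallback starts from 29: hydroboration with 9-BBN and oxidation with NaBO3·4H2O should give the C2 primary alcohol F1, and I2/PPh3/imidazole should convert it into the primary iodide F2. A nickel-catalysed reductive coupling of the alkyl iodide with the alkenyl iodide (NiCl2(dme), 4,4′-di-tert-butyl-2,2′-bipyridine, Mn powder, DMA, slow addition) would then close the same C1–C2 bond without any organoboron species and return to 31.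

Step 9. The most likely failure is erosion of facial selectivity, because magnesium may bind the ketone together with O6 instead of O8, or not chelate at all; enolization of the α,α′-dioxygenated ketone is the second risk. The fallback starts from 14: DDQ would remove the PMB group to give the α-hydroxy ketone F3. Its magnesium alkoxide is the strongest possible chelating group and should force the Cram cyclic mode on addition of excess 18, giving the diol F4. Tin-mediated alkylation (Bu2SnO, then 4-methoxybenzyl chloride, CsF, DMF) should then place the PMB group on the secondary O8 and return to 19.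

Step 14. The most likely failure is insufficient facial discrimination, because the chelate has to distinguish two branched substituents on the quaternary C7 (C8 against C11). The fallback starts from 28 as a mixture of C6 epimers: Dess–Martin oxidation would give the dienone F5, and TMSOTf/2,6-lutidine would cap O7 to give the silyloxy dienone F6. Reduction with LiBH(s-Bu)3 at −78 °C should then proceed under Felkin–Anh (non-chelation) control, in which the hydride passes the smaller C11 substituent, and give the 6S carbinol F7; by the same model a chelation-controlled hydride would give the wrong epimer. K2CO3 in MeOH removes the tertiary TMS group and returns to 28.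

Step 18. The most likely failure is slow acylation of the hindered O8 hydroxyl, with Z to E isomerization of the enoate during the long heating that this would require. The fallback starts from 32: esterification with 2-[bis(2,2,2-trifluoroethoxy)phosphoryl]propanoic acid (DCC, DMAP; the reactive acylating species is a phosphonoketene) would give the phosphonate ester F8. A Still–Gennari olefination with acetaldehyde (KN(SiMe3)2, 18-crown-6, THF, −78 °C) would then build the Z enoate on the ester already in place and return to 35.

Step 19. The most likely failure is over-reaction that also cleaves the O9 silyl ether, or incomplete cleavage at the primary O12 ether, because the two TBS ethers differ only in steric environment. The fallback starts from 35 and gives up the selectivity: complete desilylation (aqueous HF, MeCN) would give the tetraol F9, and TEMPO/PhI(OAc)2 would then oxidize its primary allylic hydroxyl and close the lactone on O6, arriving directly at 40. This path relies on the oxoammonium reagent preferring the primary alcohol over the secondary allylic O9–H and on the five-membered lactol forming faster than the six-membered one through O9.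

## Further compounds

F1 | step 16 | C2 primary alcohol from hydroboration–oxidation of 29 | OCC/C(C)=C/[C@H](O[Si](CC)(CC)CC)[C@](O)(C(=C)CO[Si](C)(C)C(C)(C)C)[C@@H](OCc1ccc(OC)cc1)[C@H](O[Si](C)(C)C(C)(C)C)/C(C)=C\I
F2 | step 16 | C2 primary iodide (alkyl iodide and Z alkenyl iodide in one chain) | ICC/C(C)=C/[C@H](O[Si](CC)(CC)CC)[C@](O)(C(=C)CO[Si](C)(C)C(C)(C)C)[C@@H](OCc1ccc(OC)cc1)[C@H](O[Si](C)(C)C(C)(C)C)/C(C)=C\I
F3 | step 9 | α-hydroxy ketone, 14 without the PMB group | CC[Si](CC)(CC)OCC(=O)[C@@H](O)[C@H](O[Si](C)(C)C(C)(C)C)/C(C)=C\I
F4 | step 9 | 7,8-diol, 19 without the PMB group | CC[Si](CC)(CC)OC[C@](O)(C(=C)CO[Si](C)(C)C(C)(C)C)[C@@H](O)[C@H](O[Si](C)(C)C(C)(C)C)/C(C)=C\I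
F5 | step 14 | C6 dienone with free O7 hydroxyl | C=C/C(C)=C/C(=O)[C@](O)(C(=C)CO[Si](C)(C)C(C)(C)C)[C@@H](OCc1ccc(OC)cc1)[C@H](O[Si](C)(C)C(C)(C)C)/C(C)=C\I
F6 | step 14 | C6 dienone with 7-O-trimethylsilyl ether | C=C/C(C)=C/C(=O)[C@](O[Si](C)(C)C)(C(=C)CO[Si](C)(C)C(C)(C)C)[C@@H](OCc1ccc(OC)cc1)[C@H](O[Si](C)(C)C(C)(C)C)/C(C)=C\I
F7 | step 14 | 6S carbinol with 7-O-trimethylsilyl ether | C=C/C(C)=C/[C@H](O)[C@](O[Si](C)(C)C)(C(=C)CO[Si](C)(C)C(C)(C)C)[C@@H](OCc1ccc(OC)cc1)[C@H](O[Si](C)(C)C(C)(C)C)/C(C)=C\I
F8 | step 18 | 8-O-{2-[bis(2,2,2-trifluoroethoxy)phosphoryl]propanoyl} ester of 32 | CC[Si](CC)(CC)O[C@H]1/C=C(\C)CC/C=C(/C)[C@@H](O[Si](C)(C)C(C)(C)C)[C@H](OC(=O)C(C)P(=O)(OCC(F)(F)F)OCC(F)(F)F)[C@@]1(O)C(=C)CO[Si](C)(C)C(C)(C)C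
F9 | step 19 | 8-O-angeloyl germacratriene-6,7,9,12-tetraol | O[C@H]1/C=C(\C)CC/C=C(/C)[C@@H](O)[C@H](OC(=O)/C(C)=C\C)[C@@]1(O)C(=C)CO
A1 | alternative 1 | macrocyclic C7 ketone with O6 acrylate, O8 angelate and 9-O-TES | C=CC(=O)O[C@H]1/C=C(\C)CC/C=C(/C)[C@@H](O[Si](CC)(CC)CC)[C@H](OC(=O)/C(C)=C\C)C1=O
A2 | alternative 1 | 9-O-triethylsilyl ether of the target | C=C1C(=O)O[C@H]2/C=C(\C)CC/C=C(/C)[C@@H](O[Si](CC)(CC)CC)[C@H](OC(=O)/C(C)=C\C)[C@@]12O
A3 | alternative 2 | thirteen-membered cyclic ether (O between C6 and C13, C7=C11 enol ether, 7,8-bis-MOM, 9-O-TBS, 12-O-TBS) | [C@H]1(OCOC)[C@H](O[Si](C)(C)C(C)(C)C)/C(C)=C\CC/C(C)=C/COC/C(CO[Si](C)(C)C(C)(C)C)=C\1OCOC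
A4 | alternative 2 | ten-membered carbocycle with free O6 hydroxyl, 7,8-bis(methoxymethoxy), 9-O-TBS and 3-(TBS-oxy)prop-1-en-2-yl on C7 | O[C@H]1/C=C(\C)CC/C=C(/C)[C@@H](O[Si](C)(C)C(C)(C)C)[C@H](OCOC)[C@]1(C(=C)CO[Si](C)(C)C(C)(C)C)OCOC
A5 | alternative 3 | cis,anti,cis tricyclic ketone (C1–C4 and C5–C10 bonds intact, 6-O-TES, 7-O-PMB, 8-O-TBS, 9-oxo) | O=C1[C@H](O[Si](C)(C)C(C)(C)C)[C@H](OCc2ccc(OC)cc2)[C@@H](O[Si](CC)(CC)CC)[C@H]2[C@]1(C)[C@@H]1CC[C@]21C
A6 | alternative 3 | (1(10)Z,4E)-8-(tert-butyldimethylsilyloxy)-7-(4-methoxybenzyloxy)-6-(triethylsilyloxy)germacra-1(10),4-dien-9-one | CC[Si](CC)(CC)O[C@H]1/C=C(\C)CC/C=C(/C)C(=O)[C@H](O[Si](C)(C)C(C)(C)C)[C@@H]1OCc2ccc(OC)cc2
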